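**Assumption:** the target SMILES has no stereocentre (the molecule is achiral), so there is no configuration to set and the "single enantiomer" requirement is met trivially.

**Retrosynthetic overview**
- Last bond: the aryl–CH2 bond between the two flanking methoxy groups, made by opening 2,2-dimethyloxetane with the arylzinc obtained by C–H metalation of 2,3,5-trimethoxybibenzyl (new step; it brings in the whole 3-hydroxy-3-methylbutyl chain).
- The bibenzyl: Catellani ortho-alkylation with ipso-hydride termination of 1-iodo-2,4,5-trimethoxybenzene with (2-bromoethyl)benzene.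
- The aryl iodide: regioselective iodination of 1,2,4-trimethoxybenzene.
- No ring is built; both benzene rings are bought.

**Route**

Step 1
Reactants: 1 1,2,4-trimethoxybenzene
Product: 2 1-iodo-2,4,5-trimethoxybenzene
Conditions: NIS (1.05 equiv), TFA (10 mol %), MeCN, rt, 2 h
Reagents that add atoms: N-iodosuccinimide, O=C1CCC(=O)N1I
Why: Electrophilic aromatic iodination (SEAr); C5 of 1 is para to one methoxy and ortho to another and is the most activated, unhindered site, so a single iodide forms; no stereocentre.

Step 2
Reactants: 2 1-iodo-2,4,5-trimethoxybenzene; 3 (2-bromoethyl)benzene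
Product: 4 1,2,5-trimethoxy-3-(2-phenylethyl)benzene (2,3,5-trimethoxybibenzyl)
Conditions: Pd(OAc)2 (10 mol %), P(2-furyl)3 (22 mol %), norbornene (2 equiv), 3 (3 equiv), Cs2CO3 (3 equiv), HCO2Na (2 equiv), MeCN, 85 °C, 18 h
Reagents that add atoms: none
Why: Catellani reaction (palladium/norbornene ortho C–H alkylation with ipso hydride termination): the C–I bond of 2 adds to zerovalent palladium, norbornene insertion and palladation of the only free ortho C–H give a palladacycle that 3 alkylates through a tetravalent palladium intermediate, norbornene is then expelled and formate delivers hydride to the ipso carbon, so the phenethyl group lands on the carbon that electrophilic substitution of 1 cannot reach; no stereocentre.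

Step 3
Reactants: 4 1,2,5-trimethoxy-3-(2-phenylethyl)benzene; 5 2,2-dimethyloxetane
Product: 10 2-methyl-4-[2,3,6-trimethoxy-4-(2-phenylethyl)phenyl]butan-2-ol, via aryllithium 6 (not isolated), via arylzinc chloride 7 (not isolated), via chlorozinc iodoalkoxide 8 (not isolated), via chlorozinc alkoxide 9 (not isolated)
Conditions: n-BuLi (1.2 equiv), THF, 0 °C to rt, 2 h; ZnCl2 (2.0 equiv), rt; then 5 (1.5 equiv), LiI (50 mol %), NiCl2(dme) (10 mol %), 4,4'-di-tert-butyl-2,2'-bipyridine (12 mol %), THF/DMA 2:1, 45 °C, 16 h; 0.5 M aq. HCl, 0 °C
Reagents that add atoms: none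
Why: Proposed new method: one-pot C–H zincation and nickel-catalysed ring-opening Negishi arylation of an oxetane with iodide relay — n-BuLi removes the one proton flanked by two methoxy groups of 4 (directed ortho-metalation, 6) and ZnCl2 gives arylzinc 7; the weakly Lewis-acidic chlorozinc species activate the oxetane oxygen so that iodide opens 5 by SN2 attack at the unhindered CH2–O carbon rather than the tertiary one, giving primary alkyl iodide 8; a low-valent nickel–bipyridine catalyst then joins 7 and 8 (halogen-atom abstraction, capture of the primary radical at aryl–nickel, reductive elimination) to give 9 and returns the iodide; the closest known reaction types are the nickel-catalysed Negishi coupling of unactivated primary alkyl iodides with arylzinc halides and the halide-relay nickel-catalysed ring-opening couplings of epoxides and aziridines, whereas to my knowledge an oxetane has not been used as the electrophile for an arylzinc reagent; no stereocentre is formed.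

**Compound list**
1 | 1,2,4-trimethoxybenzene | COc1ccc(OC)c(OC)c1 | starting material
2 | 1-iodo-2,4,5-trimethoxybenzene | COc1cc(OC)c(OC)cc1I | intermediate
3 | (2-bromoethyl)benzene | BrCCc1ccccc1 | starting material
4 | 1,2,5-trimethoxy-3-(2-phenylethyl)benzene | COc1cc(CCc2ccccc2)c(OC)c(OC)c1 | intermediate
5 | 2,2-dimethyloxetane | CC1(C)CCO1 | starting material
6 | [2,3,6-trimethoxy-4-(2-phenylethyl)phenyl]lithium | [Li]c1c(OC)cc(CCc2ccccc2)c(OC)c1OC | intermediate
7 | chloro[2,3,6-trimethoxy-4-(2-phenylethyl)phenyl]zinc | Cl[Zn]c1c(OC)cc(CCc2ccccc2)c(OC)c1OC | intermediate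
8 | chlorozinc 4-iodo-2-methylbutan-2-olate | CC(C)(CCI)O[Zn]Cl | intermediate
9 | chlorozinc 2-methyl-4-[2,3,6-trimethoxy-4-(2-phenylethyl)phenyl]butan-2-olate | COc1cc(CCc2ccccc2)c(OC)c(OC)c1CCC(C)(C)O[Zn]Cl | intermediate
10 | 2-methyl-4-[2,3,6-trimethoxy-4-(2-phenylethyl)phenyl]butan-2-ol | COc1cc(CCc2ccccc2)c(OC)c(OC)c1CCC(C)(C)O | target

**Total step count:** 3. **Longest linear sequence:** 3.

**Steps most likely to fail, with fallbacks**

Most at risk is step 3, the proposed new method. The oxetane may open at the tertiary carbon or too slowly, and the di-ortho-substituted arylzinc may transmetalate poorly. The fallback uses known chemistry, sets out from 4 and comes back at 10. Compound 4 is lithiated as before (n-BuLi, THF, 0 °C to rt), CuI (10 mol %) is added at −20 °C, and the aryl–metal is alkylated with prenyl bromide (1-bromo-3-methylbut-2-ene) to give 1,3,4-trimethoxy-2-(3-methylbut-2-en-1-yl)-5-(2-phenylethyl)benzene F1. Mukaiyama hydration of F1 (Co(acac)2 20 mol %, PhSiH3, O2 balloon, THF, rt, then PPh3 work-up) places the hydroxyl at the tertiary carbon and gives 10.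

Second is step 2. Compound 3 can eliminate to styrene under carbonate, and formate can reduce the aryl–palladium species before the relay, returning 1. The fallback sets out from 3 and comes back at 4, and fixes the phenethyl position by cross-coupling instead of C–H relay. Zinc insertion into 3 (Zn dust, LiCl, THF, 50 °C) gives (2-phenylethyl)zinc bromide F2. Separately, commercial 5-bromovanillin F3 undergoes Dakin oxidation (H2O2, aq. NaOH, 0 °C to rt) to 2-bromo-6-methoxybenzene-1,4-diol F4. Double O-methylation (MeI, K2CO3, acetone, reflux) gives 1-bromo-2,3,5-trimethoxybenzene F5. Negishi coupling of F5 with F2 (Pd(OAc)2 2 mol %, SPhos 4 mol %, THF, 60 °C) gives 4.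

Third is step 1. The very electron-rich ring can be over-iodinated or oxidised to a quinone by the N-iodo reagent. The fallback sets out from 1 and comes back at 2. Bromination with NBS (MeCN, rt) gives 1-bromo-2,4,5-trimethoxybenzene F6. Copper-catalysed aromatic halogen exchange (CuI 5 mol %, NaI 2 equiv, trans-N,N'-dimethylcyclohexane-1,2-diamine 10 mol %, dioxane, 110 °C) then gives 2.

**Further compounds**
F1 | step 3 | 1,3,4-trimethoxy-2-(3-methylbut-2-en-1-yl)-5-(2-phenylethyl)benzene | COc1cc(CCc2ccccc2)c(OC)c(OC)c1CC=C(C)C
F2 | step 2 | (2-phenylethyl)zinc bromide | Br[Zn]CCc1ccccc1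
F3 | step 2 | 5-bromovanillin (3-bromo-4-hydroxy-5-methoxybenzaldehyde, purchased) | COc1cc(C=O)cc(Br)c1O
F4 | step 2 | 2-bromo-6-methoxybenzene-1,4-diol | COc1cc(O)cc(Br)c1O
F5 | step 2 | 1-bromo-2,3,5-trimethoxybenzene | COc1cc(Br)c(OC)c(OC)c1
F6 | step 1 | 1-bromo-2,4,5-trimethoxybenzene | COc1cc(OC)c(OC)cc1Br
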